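The pyran ring F of the lower unit is cut at O1–C8a and C4a–C4. The route exploits that C4a and C8a are adjacent carbons of ring D and that C5, next to C4a, is unsubstituted and can carry a removable chlorine. The benzylated upper unit is joined 4α to a chlororesorcinol, which is converted into an ortho-silyl aryl triflate. Fluoride releases the ring-D aryne (C4a≡C8a); the free benzylic alkoxide of an anti-2-benzyloxy-3-hydroxy ester, holding lower C2 and C3, adds at C8a and the C4a carbanion acylates the ester, closing ring F in one operation. Hydrogenolysis and borohydride reduction of C4 follow.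

Key step: step 11

Remarks
- Assumption: (2R,3R)-fustin is bought as the natural isolate.
- Rings: upper unit A (benzo), B (catechol), C (pyran); lower unit D (benzo), E (catechol), F (pyran). Lower-unit atoms keep the flavan numbers they have in the target in all intermediates, also before ring F exists.
- The interflavan centre is called 4α (aryl trans to O3), because its CIP letter changes with the ring-D substituents; all SMILES carry the geometry of the target.
- U stands for the upper-unit group (2R,3S)-3,7-bis(benzyloxy)-2-[3,4-bis(benzyloxy)phenyl]chroman-4α-yl.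
- In step 9 the diamine antipode is the one that delivers the (2R,3R) adduct.

Step 1
Reactants: 1 (2R,3R)-fustin
Product: 2 (2R,3S,4R)-2-(3,4-dihydroxyphenyl)chromane-3,4,7-triol (mollisacacidin)
Conditions: NaBH4, EtOH, 0 °C to rt; AcOH to pH 6
Reagents that add atoms: none
Why: Borohydride reduction of the aryl ketone, which for 2,3-trans-dihydroflavonols should give mainly the 3,4-trans diol; the C4 configuration is of no consequence because C4 is ionised in step 3.

Step 2
Reactants: 2 mollisacacidin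
Product: 3 (2R,3S,4R)-3,4,7-tris(benzyloxy)-2-[3,4-bis(benzyloxy)phenyl]chromane
Conditions: NaH, BnBr, Bu4NI (cat.), DMF, 0 °C to rt
Reagents that add atoms: benzyl bromide, BrCc1ccccc1
Why: Williamson etherification of the three phenols and both alcohols; the 4-benzyloxy group is the later leaving group and the 3-benzyl ether stays until step 12.

Step 3
Reactants: 3 penta-O-benzylmollisacacidin; 4 5-chlororesorcinol
Product: 6 (2R,3S)-3,7-bis(benzyloxy)-2-[3,4-bis(benzyloxy)phenyl]-4α-(2-chloro-4,6-dihydroxyphenyl)chromane, via flavan-4-yl cation 5 (not isolated)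
Conditions: BF3·OEt2 (0.5 equiv), 4 (4 equiv), dioxane–CH2Cl2, 0 °C to rt
Reagents that add atoms: none
Why: Friedel–Crafts alkylation through the para-alkoxybenzylic cation 5, as in flavan-3,4-diol/phenol condensations; the arene should enter anti to the 3-benzyloxy group (4α, 3,4-trans) and bond through the carbon para to one hydroxyl of 4, which puts chlorine ortho to the new bond (ring-D C5).

Step 4
Reactants: 6 chlororesorcinol adduct
Product: 7 (2R,3S)-3,7-bis(benzyloxy)-2-[3,4-bis(benzyloxy)phenyl]-4α-(3-bromo-2-chloro-4,6-dihydroxyphenyl)chromane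
Conditions: NBS (1.0 equiv), MeCN, −40 °C
Reagents that add atoms: N-bromosuccinimide, O=C1CCC(=O)N1Br
Why: Electrophilic aromatic bromination of the free resorcinol ring, which should react far faster than the benzyl ether rings, at C4a, the only carbon para to a hydroxyl (C7–OH).

Step 5
Reactants: 7 bromide
Product: 12 3-chloro-5-hydroxy-2-(trimethylsilyl)-4-U-phenyl trifluoromethanesulfonate, via bis(trimethylsilyl) ether 8 (not isolated), via aryllithium 9 (not isolated), via lithium phenolate 10 (not isolated), via silyl ether triflate 11 (not isolated)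
Conditions: (Me3Si)2NH, Me3SiCl (cat.), THF, 65 °C, evaporate; n-BuLi, THF–Et2O, −100 to −78 °C; Tf2O, −78 to 0 °C; aq. NaHCO3
Reagents that add atoms: hexamethyldisilazane, C[Si](C)(C)N[Si](C)(C)C; triflic anhydride, O=S(=O)(C(F)(F)F)OS(=O)(=O)C(F)(F)F
Why: O-silylation, bromine–lithium exchange and retro-Brook 1,3-shift of silicon from the ortho C8a oxygen to C4a install the C-silyl group and tell the two phenols apart, since only the C8a phenolate 10 is freed for triflation while the C7 silyl ether is hydrolysed on work-up; the very low temperature is chosen so that the silyl shift outruns loss of LiCl from 9.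

Step 6
Reactants: 12 phenol silyl triflate
Product: 13 5-(benzyloxy)-3-chloro-2-(trimethylsilyl)-4-U-phenyl trifluoromethanesulfonate
Conditions: BnBr, K2CO3, acetone, rt
Reagents that add atoms: benzyl bromide, BrCc1ccccc1
Why: Williamson benzylation of the remaining phenol, which would otherwise add to the aryne itself; carbonate at room temperature should leave the silyl triflate untouched.

Step 7
Reactants: 14 (benzyloxy)acetyl chloride
Product: 15 S-ethyl 2-(benzyloxy)ethanethioate
Conditions: EtSH, Et3N, CH2Cl2, 0 °C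
Reagents that add atoms: ethanethiol, CCS
Why: Acylation of the thiol by the acid chloride.

Step 8
Reactants: 15 S-ethyl 2-(benzyloxy)ethanethioate
Product: 16 (Z)-2-(benzyloxy)-1-(ethylsulfanyl)-1-(trimethylsilyloxy)ethene
Conditions: LiN(iPr)2, Me3SiCl, THF, −78 °C
Reagents that add atoms: chlorotrimethylsilane, C[Si](C)(C)Cl
Why: Kinetic enolisation of the thioester and O-silylation should give the (Z)-silyl ketene thioacetal used in tin-promoted aldol additions.

Step 9
Reactants: 16 silyl ketene thioacetal; 17 3,4-bis(benzyloxy)benzaldehyde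
Product: 18 S-ethyl (2R,3R)-2-(benzyloxy)-3-[3,4-bis(benzyloxy)phenyl]-3-hydroxypropanethioate
Conditions: Sn(OTf)2, chiral 1-methyl-2-(piperidin-1-ylmethyl)pyrrolidine, Bu2Sn(OAc)2, CH2Cl2, −78 °C; aq. NaHCO3
Reagents that add atoms: none
Why: Asymmetric Mukaiyama aldol addition promoted by divalent tin triflate and a proline-derived diamine, which with α-benzyloxy silyl ketene thioacetals should give the anti adduct; both new centres (2R,3R) are set by the chiral promoter (reagent control).

Step 10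
Reactants: 18 hydroxy thioester
Product: 19 methyl (2R,3R)-2-(benzyloxy)-3-[3,4-bis(benzyloxy)phenyl]-3-hydroxypropanoate
Conditions: MeOH, K2CO3 (0.2 equiv), 0 °C
Reagents that add atoms: methanol, CO
Why: Transesterification of the thioester, so that the annulation releases methoxide and not a thiolate that would trap the aryne; the cold, weakly basic medium should neither epimerise C2 nor cause retro-aldol cleavage.

Step 11
Reactants: 13 silyl triflate; 19 hydroxy ester
Product: 22 (2R,3R)-3,7-bis(benzyloxy)-2-[3,4-bis(benzyloxy)phenyl]-5-chloro-6-U-chroman-4-one, via aryne 20 (not isolated), via aryl caesium 21 (not isolated)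
Conditions: CsF, 18-crown-6 (cat.), 19 (2.5 equiv), THF, 0 °C to rt, slow addition of 13
Reagents that add atoms: none
Why: Proposed new method: fluoride removes the silyl group of 13 with loss of triflate to give aryne 20, the caesium alkoxide of 19 (the only free hydroxyl present) adds at C8a, and the aryl anion 21 at C4a attacks the α-benzyloxy ester carbonyl and expels methoxide. The closest known reaction type is the fluoride-triggered annulation of arynes with salicylate esters to xanthones (O-arylation, then acylation of the aryl anion); an aliphatic secondary alkoxide of a β-hydroxy ester is the new element. Ring F, the only ring closed, forms by intermolecular O-arylation followed by a 6-exo-trig acyl substitution at C4. No stereocentre is created: C2 and C3 are carried in from 19 with their C–O, C–C and C–H bonds untouched, and C4 is set in step 13. The step needs oxygen to enter at C8a and carbon at C4a, and the chlorine at C5 secures this, since a 3-chloroaryne is attacked at the carbon remote from chlorine so that the charge develops next to the C–Cl bond. Acylation over protonation of 21 rests on the aprotic medium and the six-membered transition state, and the low temperature is meant to spare the enolisable C3–H and the now activated C5–Cl of 22.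

Step 12
Reactants: 22 benzylated chloro chromanone
Product: 23 (2R,3R)-2-(3,4-dihydroxyphenyl)-3,7-dihydroxy-6-[(2R,3S,4R)-2-(3,4-dihydroxyphenyl)-3,7-dihydroxychroman-4-yl]chroman-4-one (fisetinidol-(4α→6)-fustin)
Conditions: H2 (1 atm), Pd(OH)2/C, NaOAc, THF–MeOH, rt
Reagents that add atoms: none
Why: Hydrogenolysis of the eight benzyl ethers and hydrodechlorination of the aryl chloride ortho to the ketone (acetate takes up HCl); the doubly oxygen-conjugated aryl ketone and the ring C2–O1 bonds should survive, as in debenzylations of dihydroflavonols.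

Step 13
Reactants: 23 fisetinidol-(4α→6)-fustin
Product: 24 (2R,3S,4R)-2-(3,4-dihydroxyphenyl)-6-[(2R,3S,4R)-2-(3,4-dihydroxyphenyl)-3,7-dihydroxychroman-4-yl]chromane-3,4,7-triol (CNP0280090.3)
Conditions: NaBH4, EtOH, 0 °C; AcOH to pH 6; Sephadex LH-20
Reagents that add atoms: none
Why: Borohydride reduction of the dihydroflavonol carbonyl, which as with fustin in step 1 should deliver hydride so that the new 4-hydroxyl is equatorial and trans to 3-OH (lower C4 R, substrate control); it is done last and worked up near neutral pH because this benzylic hydroxyl para to 7-OH ionises readily in acid.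

Compound list
1 | (2R,3R)-fustin, (2R,3R)-2-(3,4-dihydroxyphenyl)-3,7-dihydroxychroman-4-one | Oc1ccc2c(c1)O[C@H](c1ccc(O)c(O)c1)[C@@H](O)C2=O | starting material
2 | (2R,3S,4R)-2-(3,4-dihydroxyphenyl)chromane-3,4,7-triol (mollisacacidin) | Oc1ccc2c(c1)O[C@H](c1ccc(O)c(O)c1)[C@@H](O)[C@@H]2O | intermediate
3 | (2R,3S,4R)-3,4,7-tris(benzyloxy)-2-[3,4-bis(benzyloxy)phenyl]chromane | c1ccccc1COc1ccc2c(c1)O[C@H](c1ccc(OCc3ccccc3)c(OCc3ccccc3)c1)[C@@H](OCc1ccccc1)[C@@H]2OCc1ccccc1 | intermediate
4 | 5-chlororesorcinol | Oc1cc(O)cc(Cl)c1 | starting material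
5 | (2R,3S)-3,7-bis(benzyloxy)-2-[3,4-bis(benzyloxy)phenyl]chroman-4-ylium (flavan-4-yl cation) | c1ccccc1COc1ccc2c(c1)O[C@H](c1ccc(OCc3ccccc3)c(OCc3ccccc3)c1)[C@@H](OCc1ccccc1)[CH+]2 | intermediate
6 | (2R,3S)-3,7-bis(benzyloxy)-2-[3,4-bis(benzyloxy)phenyl]-4α-(2-chloro-4,6-dihydroxyphenyl)chromane | c1ccccc1COc1ccc2c(c1)O[C@H](c1ccc(OCc3ccccc3)c(OCc3ccccc3)c1)[C@@H](OCc1ccccc1)[C@@H]2c1c(Cl)cc(O)cc1O | intermediate
7 | (2R,3S)-3,7-bis(benzyloxy)-2-[3,4-bis(benzyloxy)phenyl]-4α-(3-bromo-2-chloro-4,6-dihydroxyphenyl)chromane | c1ccccc1COc1ccc2c(c1)O[C@H](c1ccc(OCc3ccccc3)c(OCc3ccccc3)c1)[C@@H](OCc1ccccc1)[C@@H]2c1c(Cl)c(Br)c(O)cc1O | intermediate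
8 | bis(trimethylsilyl) ether of 7 (C7 and C8a oxygens silylated) | c1ccccc1COc1ccc2c(c1)O[C@H](c1ccc(OCc3ccccc3)c(OCc3ccccc3)c1)[C@@H](OCc1ccccc1)[C@@H]2c1c(Cl)c(Br)c(O[Si](C)(C)C)cc1O[Si](C)(C)C | intermediate
9 | aryllithium from 8 (lithium at C4a in place of bromine) | c1ccccc1COc1ccc2c(c1)O[C@H](c1ccc(OCc3ccccc3)c(OCc3ccccc3)c1)[C@@H](OCc1ccccc1)[C@@H]2c1c(Cl)c([Li])c(O[Si](C)(C)C)cc1O[Si](C)(C)C | intermediate
10 | lithium phenolate after silyl shift (C4a–SiMe3, C8a–OLi, C7–OSiMe3) | c1ccccc1COc1ccc2c(c1)O[C@H](c1ccc(OCc3ccccc3)c(OCc3ccccc3)c1)[C@@H](OCc1ccccc1)[C@@H]2c1c(Cl)c([Si](C)(C)C)c([O-])cc1O[Si](C)(C)C.[Li+] | intermediate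
11 | 3-chloro-2-(trimethylsilyl)-5-(trimethylsilyloxy)-4-U-phenyl trifluoromethanesulfonate | c1ccccc1COc1ccc2c(c1)O[C@H](c1ccc(OCc3ccccc3)c(OCc3ccccc3)c1)[C@@H](OCc1ccccc1)[C@@H]2c1c(Cl)c([Si](C)(C)C)c(OS(=O)(=O)C(F)(F)F)cc1O[Si](C)(C)C | intermediate
12 | 3-chloro-5-hydroxy-2-(trimethylsilyl)-4-U-phenyl trifluoromethanesulfonate (ring D: C5–Cl, C4a–SiMe3, C8a–OTf, C7–OH) | c1ccccc1COc1ccc2c(c1)O[C@H](c1ccc(OCc3ccccc3)c(OCc3ccccc3)c1)[C@@H](OCc1ccccc1)[C@@H]2c1c(Cl)c([Si](C)(C)C)c(OS(=O)(=O)C(F)(F)F)cc1O | intermediate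
13 | 5-(benzyloxy)-3-chloro-2-(trimethylsilyl)-4-U-phenyl trifluoromethanesulfonate | c1ccccc1COc1ccc2c(c1)O[C@H](c1ccc(OCc3ccccc3)c(OCc3ccccc3)c1)[C@@H](OCc1ccccc1)[C@@H]2c1c(Cl)c([Si](C)(C)C)c(OS(=O)(=O)C(F)(F)F)cc1OCc1ccccc1 | intermediate
14 | (benzyloxy)acetyl chloride | O=C(Cl)COCc1ccccc1 | starting material
15 | S-ethyl 2-(benzyloxy)ethanethioate | CCSC(=O)COCc1ccccc1 | intermediate
16 | (Z)-2-(benzyloxy)-1-(ethylsulfanyl)-1-(trimethylsilyloxy)ethene | CCS/C(O[Si](C)(C)C)=C\OCc1ccccc1 | intermediate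
17 | 3,4-bis(benzyloxy)benzaldehyde | O=Cc1ccc(OCc2ccccc2)c(OCc2ccccc2)c1 | starting material
18 | S-ethyl (2R,3R)-2-(benzyloxy)-3-[3,4-bis(benzyloxy)phenyl]-3-hydroxypropanethioate | O[C@H](c1ccc(OCc2ccccc2)c(OCc2ccccc2)c1)[C@@H](OCc1ccccc1)C(=O)SCC | intermediate
19 | methyl (2R,3R)-2-(benzyloxy)-3-[3,4-bis(benzyloxy)phenyl]-3-hydroxypropanoate | O[C@H](c1ccc(OCc2ccccc2)c(OCc2ccccc2)c1)[C@@H](OCc1ccccc1)C(=O)OC | intermediate
20 | ring-D aryne, U-substituted 2-(benzyloxy)-6-chloro-4,5-didehydrobenzene (C4a≡C8a, Cl at C5) | c1ccccc1COc1ccc2c(c1)O[C@H](c1ccc(OCc3ccccc3)c(OCc3ccccc3)c1)[C@@H](OCc1ccccc1)[C@@H]2C1=C(Cl)C#CC=C1OCc1ccccc1 | intermediate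
21 | aryl caesium: C8a aryl ether of 19 with the carbanion at C4a | c1ccccc1COc1ccc2c(c1)O[C@H](c1ccc(OCc3ccccc3)c(OCc3ccccc3)c1)[C@@H](OCc1ccccc1)[C@@H]2c1c(Cl)[c-]c(O[C@H](c3ccc(OCc4ccccc4)c(OCc4ccccc4)c3)[C@@H](OCc3ccccc3)C(=O)OC)cc1OCc1ccccc1.[Cs+] | intermediate
22 | (2R,3R)-3,7-bis(benzyloxy)-2-[3,4-bis(benzyloxy)phenyl]-5-chloro-6-U-chroman-4-one | c1ccccc1COc1ccc2c(c1)O[C@H](c1ccc(OCc3ccccc3)c(OCc3ccccc3)c1)[C@@H](OCc1ccccc1)[C@@H]2c1c(Cl)c2c(cc1OCc1ccccc1)O[C@H](c1ccc(OCc3ccccc3)c(OCc3ccccc3)c1)[C@@H](OCc1ccccc1)C2=O | intermediate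
23 | (2R,3R)-2-(3,4-dihydroxyphenyl)-3,7-dihydroxy-6-[(2R,3S,4R)-2-(3,4-dihydroxyphenyl)-3,7-dihydroxychroman-4-yl]chroman-4-one | Oc1ccc2c(c1)O[C@H](c1ccc(O)c(O)c1)[C@@H](O)[C@@H]2c1cc2c(cc1O)O[C@H](c1ccc(O)c(O)c1)[C@@H](O)C2=O | intermediate
24 | (2R,3S,4R)-2-(3,4-dihydroxyphenyl)-6-[(2R,3S,4R)-2-(3,4-dihydroxyphenyl)-3,7-dihydroxychroman-4-yl]chromane-3,4,7-triol (CNP0280090.3) | Oc1ccc2c(c1)O[C@H](c1ccc(O)c(O)c1)[C@@H](O)[C@@H]2c1cc2c(cc1O)O[C@H](c1ccc(O)c(O)c1)[C@@H](O)[C@@H]2O | target

Total step count: 13. Longest linear sequence: 9 steps (steps 1–6 and 11–13, from 1 to 24); steps 7–10 form the side branch to 19.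

Steps most likely to fail

Step 11 (proposed new method). The aryl anion may be protonated before it reaches the ester, which would leave a plain O-aryl ether. The alkoxide of 19 may also undergo retro-aldol cleavage, and the chromanone may ring-open or epimerise under the basic fluoride medium. The fallback uses known chemistry, sets out from 3 and comes back at 23. Cation 5, generated from 3 with BF3·OEt2 in dioxane–CH2Cl2, is trapped by unprotected (2R,3R)-fustin 1 in excess. Fustin's resorcinol-type ring should react at C6 (para to O1, ortho to 7-OH) and anti to the 3-benzyloxy group, in a classical flavan-4-yl cation/phenol condensation. This gives 6-U-(2R,3R)-fustin F1, and hydrogenolysis (H2, Pd(OH)2/C, THF–MeOH) gives 23. In this fallback ring F comes ready-made from fustin.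

Step 3. The cation may attack the carbon between the two hydroxyls of 4, or react only sluggishly at the chlorine-flanked carbon, so that self-condensation of the benzylated unit competes. The fallback gives up the directing chlorine, sets out from 3 and comes back at 23. Cation 5 is trapped by commercial 4-bromoresorcinol, whose only open carbon para to a hydroxyl is the desired one and which already carries bromine at C4a. This gives (2R,3S)-3,7-bis(benzyloxy)-2-[3,4-bis(benzyloxy)phenyl]-4α-(5-bromo-2,4-dihydroxyphenyl)chromane F2. The silylation, exchange and triflation sequence of step 5 gives 5-hydroxy-2-(trimethylsilyl)-4-U-phenyl trifluoromethanesulfonate F3, and benzylation as in step 6 gives 5-(benzyloxy)-2-(trimethylsilyl)-4-U-phenyl trifluoromethanesulfonate F4. Annulation with 19 as in step 11 gives (2R,3R)-3,7-bis(benzyloxy)-2-[3,4-bis(benzyloxy)phenyl]-6-U-chroman-4-one F5. Without chlorine the two orientations of addition are not controlled and would have to be separated. Hydrogenolysis as in step 12 then gives 23.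

Step 12. Hydrodechlorination of the hindered C5–Cl may stay incomplete, or the ketone may be over-reduced during the long hydrogenolysis of eight benzyl ethers. The fallback separates the two events, sets out from 22 and comes back at 23. Benzyl groups are removed without hydrogen by BCl3 and pentamethylbenzene (CH2Cl2, −78 °C) to give (2R,3R)-5-chloro-2-(3,4-dihydroxyphenyl)-3,7-dihydroxy-6-[(2R,3S)-2-(3,4-dihydroxyphenyl)-3,7-dihydroxychroman-4α-yl]chroman-4-one F6. The chlorine alone is then removed with H2, Pd/C and Et3N in MeOH to give 23.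

Further compounds
F1 | step 11 | 6-U-(2R,3R)-fustin, (2R,3R)-2-(3,4-dihydroxyphenyl)-3,7-dihydroxy-6-U-chroman-4-one | c1ccccc1COc1ccc2c(c1)O[C@H](c1ccc(OCc3ccccc3)c(OCc3ccccc3)c1)[C@@H](OCc1ccccc1)[C@@H]2c1cc2c(cc1O)O[C@H](c1ccc(O)c(O)c1)[C@@H](O)C2=O
F2 | step 3 | (2R,3S)-3,7-bis(benzyloxy)-2-[3,4-bis(benzyloxy)phenyl]-4α-(5-bromo-2,4-dihydroxyphenyl)chromane | c1ccccc1COc1ccc2c(c1)O[C@H](c1ccc(OCc3ccccc3)c(OCc3ccccc3)c1)[C@@H](OCc1ccccc1)[C@@H]2c1cc(Br)c(O)cc1O
F3 | step 3 | 5-hydroxy-2-(trimethylsilyl)-4-U-phenyl trifluoromethanesulfonate | c1ccccc1COc1ccc2c(c1)O[C@H](c1ccc(OCc3ccccc3)c(OCc3ccccc3)c1)[C@@H](OCc1ccccc1)[C@@H]2c1cc([Si](C)(C)C)c(OS(=O)(=O)C(F)(F)F)cc1O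
F4 | step 3 | 5-(benzyloxy)-2-(trimethylsilyl)-4-U-phenyl trifluoromethanesulfonate | c1ccccc1COc1ccc2c(c1)O[C@H](c1ccc(OCc3ccccc3)c(OCc3ccccc3)c1)[C@@H](OCc1ccccc1)[C@@H]2c1cc([Si](C)(C)C)c(OS(=O)(=O)C(F)(F)F)cc1OCc1ccccc1
F5 | step 3 | (2R,3R)-3,7-bis(benzyloxy)-2-[3,4-bis(benzyloxy)phenyl]-6-U-chroman-4-one | c1ccccc1COc1ccc2c(c1)O[C@H](c1ccc(OCc3ccccc3)c(OCc3ccccc3)c1)[C@@H](OCc1ccccc1)[C@@H]2c1cc2c(cc1OCc1ccccc1)O[C@H](c1ccc(OCc3ccccc3)c(OCc3ccccc3)c1)[C@@H](OCc1ccccc1)C2=O
F6 | step 12 | (2R,3R)-5-chloro-2-(3,4-dihydroxyphenyl)-3,7-dihydroxy-6-[(2R,3S)-2-(3,4-dihydroxyphenyl)-3,7-dihydroxychroman-4α-yl]chroman-4-one | Oc1ccc2c(c1)O[C@H](c1ccc(O)c(O)c1)[C@@H](O)[C@@H]2c1c(Cl)c2c(cc1O)O[C@H](c1ccc(O)c(O)c1)[C@@H](O)C2=O
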